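The ten-membered carbocycle is disconnected at C7–C8 (germacrane numbering). The target holds there a homoallylic alcohol, O–C8–C7–C11=C13, whose allyl part is the 2-acylallyl unit of the α-methylene-γ-butyrolactone ring: the retron of a carbonyl allylation. The precursor is an open-chain 3-(bromomethyl)butenolide, in which the lactone is the only ring and C6 and C2 the only stereocentres, carrying a C8 aldehyde at the end of the C5–C9 chain. One CrCl2-mediated Barbier allylation closes the carbocycle, sets C7 and C8 from C6 and unmasks the exocyclic methylene. A Mitsunobu esterification with the separately made epoxy acid then inverts C8.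

Key step: step 20

Remark: germacrane numbering is used (ring C1–C10, lactone carbons C11–C13 with the ring oxygen on C6, methyls C14 on C10 and C15 on C4); TBS = tert-butyldimethylsilyl; compounds 1, 10 and 20 are taken as commercial; the catalyst enantiomers in steps 10 and 14 are assigned from the accepted transition-state models, and the antipode would be used if a Mosher analysis showed the opposite sense.

Step 1
Reactants: 1 (2E)-but-2-enal
Product: 2 (2Z)-2-iodobut-2-enal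
Conditions: I2, K2CO3, DMAP (20 mol%), THF/H2O, rt
Reagents that add atoms: iodine, II
Why: Baylis–Hillman-type α-iodination (conjugate addition of DMAP, iodination of the enolate, E1cB loss of DMAP) keeps the methyl group trans to the formyl group, so that iodine and methyl end up cis.

Step 2
Reactants: 2 (2Z)-2-iodobut-2-enal
Product: 3 (2Z)-2-iodobut-2-en-1-ol
Conditions: NaBH4, CeCl3·7H2O, MeOH, 0 °C
Reagents that add atoms: none
Why: Luche 1,2-reduction of the enal leaves the vinyl iodide and the alkene geometry untouched.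

Step 3
Reactants: 3 (2Z)-2-iodobut-2-en-1-ol
Product: 4 tert-butyl{[(2Z)-2-iodobut-2-en-1-yl]oxy}dimethylsilane
Conditions: TBSCl, imidazole, DMF, 0 °C to rt
Reagents that add atoms: tert-butyldimethylsilyl chloride, C[Si](C)(Cl)C(C)(C)C
Why: Standard silylation of a primary alcohol, needed so that the later hydroxymethyl group is the only free hydroxyl.

Step 4
Reactants: 4 tert-butyl{[(2Z)-2-iodobut-2-en-1-yl]oxy}dimethylsilane
Product: 6 (2E)-2-[(TBSO)methyl]but-2-en-1-ol (CH2OH cis to CH3), via vinyllithium 5 (not isolated)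
Conditions: t-BuLi (2.1 equiv), Et2O, −78 °C; then (CH2O)n, −78 °C to rt
Reagents that add atoms: formaldehyde (from paraformaldehyde), C=O
Why: Iodine–lithium exchange with retention of geometry and hydroxymethylation of the vinyllithium place the new CH2OH cis to the methyl group, β-elimination of silanolate being slow at −78 °C.

Step 5
Reactants: 6 (2E)-2-[(TBSO)methyl]but-2-en-1-ol
Product: 7 {(2R,3R)-2-[(TBSO)methyl]-3-methyloxiran-2-yl}methanol
Conditions: Ti(OiPr)4 (10 mol%), L-(+)-diethyl tartrate (12 mol%), t-BuOOH, 4 Å molecular sieves, CH2Cl2, −20 °C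
Reagents that add atoms: tert-butyl hydroperoxide, CC(C)(C)OO
Why: Katsuki–Sharpless asymmetric epoxidation directed by the free allylic hydroxyl, in which the L-(+)-tartrate complex should deliver oxygen to the face that gives the (2R,3R)-epoxide while the alkene geometry fixes methyl cis to CH2OH.

Step 6
Reactants: 7 {(2R,3R)-2-[(TBSO)methyl]-3-methyloxiran-2-yl}methanol
Product: 9 (2R,3R)-2-[(TBSO)methyl]-3-methyloxirane-2-carboxylic acid, via epoxy aldehyde 8 (not isolated)
Conditions: TEMPO (20 mol%), PhI(OAc)2 (2.2 equiv), MeCN/H2O (1:1), rt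
Reagents that add atoms: water, O
Why: Oxoammonium (TEMPO) oxidation to the aldehyde and then of its hydrate to the acid is near neutral and spares the epoxide and the silyl ether.

Step 7
Reactants: 10 4-methyl-5,6-dihydro-2H-pyran-2-one
Product: 11 (2Z)-5-hydroxy-N-methoxy-N,3-dimethylpent-2-enamide
Conditions: MeNH(OMe)·HCl, Me3Al, CH2Cl2, 0 °C to rt
Reagents that add atoms: N,O-dimethylhydroxylamine hydrochloride, Cl.CNOC
Why: Weinreb aminolysis of the lactone by the aluminium amide opens the ring, and the Z geometry of C1=C10 is inherited from the ring.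

Step 8
Reactants: 11 (2Z)-5-hydroxy-N-methoxy-N,3-dimethylpent-2-enamide
Product: 12 (2Z)-5-(TBSO)-N-methoxy-N,3-dimethylpent-2-enamide
Conditions: TBSCl, imidazole, DMF, rt
Reagents that add atoms: tert-butyldimethylsilyl chloride, C[Si](C)(Cl)C(C)(C)C
Why: Silylation of the primary alcohol prevents relactonisation and lactol formation in the next step.

Step 9
Reactants: 12 (2Z)-5-(TBSO)-N-methoxy-N,3-dimethylpent-2-enamide
Product: 13 (2Z)-5-(TBSO)-3-methylpent-2-enal
Conditions: iBu2AlH, THF, −78 °C; aqueous potassium sodium tartrate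
Reagents that add atoms: none
Why: Weinreb amide reduction stops at the chelated tetrahedral intermediate, which releases the Z-enal only on work-up.

Step 10
Reactants: 13 (2Z)-5-(TBSO)-3-methylpent-2-enal
Product: 14 (4R,5Z)-8-(TBSO)-6-methyloct-5-en-1-yn-4-ol
Conditions: allenylboronic acid pinacol ester (1.5 equiv), (R)-TRIP (10 mol%), 4 Å molecular sieves, toluene, −20 °C
Reagents that add atoms: allenylboronic acid pinacol ester, C=C=CB1OC(C)(C)C(C)(C)O1
Why: Chiral phosphoric acid-catalysed propargylation (SE2' allenylboration through a six-membered chair in which the acid binds the boronate oxygen and the formyl hydrogen) should add to the Re face of the enal and set C2 as R.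

Step 11
Reactants: 14 (4R,5Z)-8-(TBSO)-6-methyloct-5-en-1-yn-4-ol
Product: 15 (4R,5Z)-4,8-bis(TBSO)-6-methyloct-5-en-1-yne
Conditions: TBSCl, imidazole, DMAP (cat.), DMF, rt
Reagents that add atoms: tert-butyldimethylsilyl chloride, C[Si](C)(Cl)C(C)(C)C
Why: Silylation of the secondary allylic alcohol protects C2–OH until the last step.

Step 12
Reactants: 15 (4R,5Z)-4,8-bis(TBSO)-6-methyloct-5-en-1-yne
Product: 18 (2E,5R,6Z)-5,9-bis(TBSO)-3,7-dimethylnona-2,6-dien-1-ol, via vinylalane 16 (not isolated), via lithium alanate 17 (not isolated)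
Conditions: Me3Al, Cp2ZrCl2 (25 mol%), CH2Cl2, 0 °C to rt; evaporate; n-BuLi, hexane/THF, −78 °C; (CH2O)n, −78 °C to rt
Reagents that add atoms: trimethylaluminium, C[Al](C)C; formaldehyde (from paraformaldehyde), C=O
Why: Negishi zirconium-catalysed carboalumination adds methyl and aluminium syn with methyl on the internal carbon, which fixes the E-trisubstituted C4=C5 alkene, and the alanate is hydroxymethylated with retention.

Step 13
Reactants: 18 (2E,5R,6Z)-5,9-bis(TBSO)-3,7-dimethylnona-2,6-dien-1-ol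
Product: 19 (2E,5R,6Z)-5,9-bis(TBSO)-3,7-dimethylnona-2,6-dienal
Conditions: MnO2, CH2Cl2, rt
Reagents that add atoms: none
Why: MnO2 oxidises the allylic alcohol selectively and should not isomerise the alkene.

Step 14
Reactants: 19 (2E,5R,6Z)-5,9-bis(TBSO)-3,7-dimethylnona-2,6-dienal; 20 tert-butyl(dimethyl)(prop-2-yn-1-yloxy)silane
Product: 22 (4R,5E,8R,9Z)-1,8,12-tris(TBSO)-6,10-dimethyldodeca-5,9-dien-2-yn-4-ol, via methylzinc acetylide 21 (not isolated)
Conditions: Me2Zn (3 equiv), (S,S)-ProPhenol (20 mol%), Ph3PO (40 mol%), toluene, 0 °C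
Reagents that add atoms: none
Why: ProPhenol dinuclear-zinc catalysed asymmetric alkynylation adds the zinc acetylide 1,2 to the enal on the Si face and should set C6 as R.

Step 15
Reactants: 22 (4R,5E,8R,9Z)-1,8,12-tris(TBSO)-6,10-dimethyldodeca-5,9-dien-2-yn-4-ol
Product: 24 (2Z,4R,5E,8R,9Z)-1,8,12-tris(TBSO)-2-iodo-6,10-dimethyldodeca-2,5,9-trien-4-ol, via cyclic alkenylaluminate 23 (not isolated)
Conditions: NaAlH2(OCH2CH2OCH3)2, THF, −20 to 0 °C; then I2, THF, −78 °C
Reagents that add atoms: iodine, II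
Why: Hydroxyl-directed trans-hydroalumination puts aluminium on the distal alkyne carbon C11 in a five-membered oxa-aluminacycle and iodinolysis with retention gives the Z-γ-iodo allylic alcohol, the C13 ether oxygen not directing and the low temperature holding back elimination to an allene.

Step 16
Reactants: 24 (2Z,4R,5E,8R,9Z)-1,8,12-tris(TBSO)-2-iodo-6,10-dimethyldodeca-2,5,9-trien-4-ol
Product: 25 (5R)-5-[(1E,4R,5Z)-4,8-bis(TBSO)-2,6-dimethylocta-1,5-dien-1-yl]-3-[(TBSO)methyl]furan-2(5H)-one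
Conditions: Pd(PPh3)4 (5 mol%), CO (1 atm), K2CO3, THF, 45 °C
Reagents that add atoms: carbon monoxide, [C-]#[O+]
Why: Palladium-catalysed carbonylative lactonisation (oxidative addition of zerovalent palladium, CO insertion, capture of the acylpalladium by the cis C6 hydroxyl) closes the butenolide without involving C6, and the weak heterogeneous base limits epimerisation of the γ-position.

Step 17
Reactants: 25 (5R)-5-[(1E,4R,5Z)-4,8-bis(TBSO)-2,6-dimethylocta-1,5-dien-1-yl]-3-[(TBSO)methyl]furan-2(5H)-one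
Product: 26 (5R)-5-[(1E,4R,5Z)-8-hydroxy-4-(TBSO)-2,6-dimethylocta-1,5-dien-1-yl]-3-(hydroxymethyl)furan-2(5H)-one
Conditions: HF·pyridine, pyridine, THF, 0 °C
Reagents that add atoms: none
Why: Selective desilylation, the two primary silyl ethers being cleaved by buffered HF·pyridine much faster than the secondary allylic one at C2.

Step 18
Reactants: 26 (5R)-5-[(1E,4R,5Z)-8-hydroxy-4-(TBSO)-2,6-dimethylocta-1,5-dien-1-yl]-3-(hydroxymethyl)furan-2(5H)-one
Product: 27 (5R)-3-(bromomethyl)-5-[(1E,4R,5Z)-8-hydroxy-4-(TBSO)-2,6-dimethylocta-1,5-dien-1-yl]furan-2(5H)-one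
Conditions: NBS, Me2S, CH2Cl2, −20 to 0 °C
Reagents that add atoms: N-bromosuccinimide, O=C1CCC(=O)N1Br
Why: Corey–Kim halogenation converts only the activated allylic alcohol into the bromide, whereas the saturated C8 alcohol is returned unchanged on work-up.

Step 19
Reactants: 27 (5R)-3-(bromomethyl)-5-[(1E,4R,5Z)-8-hydroxy-4-(TBSO)-2,6-dimethylocta-1,5-dien-1-yl]furan-2(5H)-one
Product: 28 (3Z,5R,7E)-8-[(2R)-4-(bromomethyl)-5-oxo-2,5-dihydrofuran-2-yl]-5-(TBSO)-3,7-dimethylocta-3,7-dienal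
Conditions: Dess–Martin periodinane, NaHCO3, CH2Cl2, 0 °C; used crude
Reagents that add atoms: none
Why: Buffered Dess–Martin oxidation gives the β,γ-unsaturated aldehyde without base, so that migration of the C1=C10 alkene into conjugation is avoided.

Step 20
Reactants: 28 (3Z,5R,7E)-8-[(2R)-4-(bromomethyl)-5-oxo-2,5-dihydrofuran-2-yl]-5-(TBSO)-3,7-dimethylocta-3,7-dienal
Product: 30 (3aR,4S,6Z,8R,10E,11aR)-4-hydroxy-8-(TBSO)-6,10-dimethyl-3-methylidene-3a,4,5,8,9,11a-hexahydrocyclodeca[b]furan-2(3H)-one, via allylchromium dichloride 29 (not isolated)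
Conditions: CrCl2 (10 equiv), THF/DMF, rt, syringe-pump addition of 28 (final 2 mM)
Reagents that add atoms: none
Why: Two equivalents of CrCl2 reduce the allylic bromide to the allylchromium species 29 (trivalent chromium), which adds to the tethered aldehyde through its γ-carbon C7 in a six-membered chair (SE2' carbonyl allylation), forming C7–C8 and moving the double bond to C11=C13. The closest known reactions are the intermolecular Nozaki–Hiyama/Barbier allylation of aldehydes with 3-(bromomethyl)furan-2(5H)-ones and the CrCl2-mediated Barbier macrocyclisation of 2-(bromomethyl)acrylates to ten-membered germacranolides. The ten-membered carbocycle is closed by intramolecular carbonyl allylation (10-exo-trig attack on the C8 aldehyde), the lactone ring being already in place. C7 is controlled by C6, because the aldehyde can reach the allyl face anti to the C5 branch without the C5/C9 syn-pentane contact of the other face, which should give the trans-fused lactone; C8 is controlled by the chair, in which the ring-locked E-allyl unit holds C6 equatorial and the C9 branch of the aldehyde sits equatorial, which should give the 7,8-anti (8S) alcohol. The step needs γ- over α-attack, ring closure over dimerisation and one of four diastereomers: the first is inherent in allylchromium reagents, the second is secured by slow addition at high dilution and the third by the single stereocentre C6 next to the reacting carbon.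

Step 21
Reactants: 30 (3aR,4S,6Z,8R,10E,11aR)-4-hydroxy-8-(TBSO)-6,10-dimethyl-3-methylidene-3a,4,5,8,9,11a-hexahydrocyclodeca[b]furan-2(3H)-one; 9 (2R,3R)-2-[(TBSO)methyl]-3-methyloxirane-2-carboxylic acid
Product: 32 (3aR,4R,6Z,8R,10E,11aR)-8-(TBSO)-6,10-dimethyl-3-methylidene-2-oxo-2,3,3a,4,5,8,9,11a-octahydrocyclodeca[b]furan-4-yl (2R,3R)-2-[(TBSO)methyl]-3-methyloxirane-2-carboxylate, via alkoxyphosphonium carboxylate 31 (not isolated)
Conditions: PPh3, DIAD, toluene, 0 °C to rt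
Reagents that add atoms: none
Why: Mitsunobu esterification, in which the carboxylate of the acidic glycidic acid 9 displaces the alkoxyphosphonium ion by SN2 with inversion and so turns the 8S alcohol into the 8R ester under neutral conditions.

Step 22
Reactants: 32 (3aR,4R,6Z,8R,10E,11aR)-8-(TBSO)-6,10-dimethyl-3-methylidene-2-oxo-2,3,3a,4,5,8,9,11a-octahydrocyclodeca[b]furan-4-yl (2R,3R)-2-[(TBSO)methyl]-3-methyloxirane-2-carboxylate
Product: 33 (3aR,4R,6Z,8R,10E,11aR)-8-hydroxy-6,10-dimethyl-3-methylidene-2-oxo-2,3,3a,4,5,8,9,11a-octahydrocyclodeca[b]furan-4-yl (2R,3R)-2-(hydroxymethyl)-3-methyloxirane-2-carboxylate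
Conditions: HF·pyridine, pyridine, THF, 0 °C to rt
Reagents that add atoms: none
Why: Fluoride-mediated desilylation under buffered, non-basic conditions removes both silyl ethers without Payne rearrangement of the epoxy alcohol or conjugate addition to the α-methylene lactone.

Compound list

1 | (2E)-but-2-enal | C/C=C/C=O | starting material
2 | (2Z)-2-iodobut-2-enal | C/C=C(\I)C=O | intermediate
3 | (2Z)-2-iodobut-2-en-1-ol | C/C=C(\I)CO | intermediate
4 | tert-butyl{[(2Z)-2-iodobut-2-en-1-yl]oxy}dimethylsilane | C/C=C(\I)CO[Si](C)(C)C(C)(C)C | intermediate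
5 | [(2E)-1-(TBSO)but-2-en-2-yl]lithium (Li cis to CH3) | C/C=C(\[Li])CO[Si](C)(C)C(C)(C)C | intermediate
6 | (2E)-2-[(TBSO)methyl]but-2-en-1-ol | C/C=C(\CO)CO[Si](C)(C)C(C)(C)C | intermediate
7 | {(2R,3R)-2-[(TBSO)methyl]-3-methyloxiran-2-yl}methanol | OC[C@]1(CO[Si](C)(C)C(C)(C)C)O[C@@H]1C | intermediate
8 | (2R,3R)-2-[(TBSO)methyl]-3-methyloxirane-2-carbaldehyde | O=C[C@]1(CO[Si](C)(C)C(C)(C)C)O[C@@H]1C | intermediate
9 | (2R,3R)-2-[(TBSO)methyl]-3-methyloxirane-2-carboxylic acid | OC(=O)[C@]1(CO[Si](C)(C)C(C)(C)C)O[C@@H]1C | intermediate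
10 | 4-methyl-5,6-dihydro-2H-pyran-2-one (anhydromevalonolactone) | CC1=CC(=O)OCC1 | starting material
11 | (2Z)-5-hydroxy-N-methoxy-N,3-dimethylpent-2-enamide | CON(C)C(=O)/C=C(/C)CCO | intermediate
12 | (2Z)-5-(TBSO)-N-methoxy-N,3-dimethylpent-2-enamide | CON(C)C(=O)/C=C(/C)CCO[Si](C)(C)C(C)(C)C | intermediate
13 | (2Z)-5-(TBSO)-3-methylpent-2-enal | O=C/C=C(/C)CCO[Si](C)(C)C(C)(C)C | intermediate
14 | (4R,5Z)-8-(TBSO)-6-methyloct-5-en-1-yn-4-ol | C#CC[C@@H](O)/C=C(/C)CCO[Si](C)(C)C(C)(C)C | intermediate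
15 | (4R,5Z)-4,8-bis(TBSO)-6-methyloct-5-en-1-yne | C#CC[C@@H](O[Si](C)(C)C(C)(C)C)/C=C(/C)CCO[Si](C)(C)C(C)(C)C | intermediate
16 | [(1E,4R,5Z)-4,8-bis(TBSO)-2,6-dimethylocta-1,5-dien-1-yl]dimethylalane | C[Al](C)/C=C(\C)C[C@@H](O[Si](C)(C)C(C)(C)C)/C=C(/C)CCO[Si](C)(C)C(C)(C)C | intermediate
17 | lithium butyl[(1E,4R,5Z)-4,8-bis(TBSO)-2,6-dimethylocta-1,5-dien-1-yl]dimethylaluminate | [Li+].CCCC[Al-](C)(C)/C=C(\C)C[C@@H](O[Si](C)(C)C(C)(C)C)/C=C(/C)CCO[Si](C)(C)C(C)(C)C | intermediate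
18 | (2E,5R,6Z)-5,9-bis(TBSO)-3,7-dimethylnona-2,6-dien-1-ol | OC/C=C(\C)C[C@@H](O[Si](C)(C)C(C)(C)C)/C=C(/C)CCO[Si](C)(C)C(C)(C)C | intermediate
19 | (2E,5R,6Z)-5,9-bis(TBSO)-3,7-dimethylnona-2,6-dienal | O=C/C=C(\C)C[C@@H](O[Si](C)(C)C(C)(C)C)/C=C(/C)CCO[Si](C)(C)C(C)(C)C | intermediate
20 | tert-butyl(dimethyl)(prop-2-yn-1-yloxy)silane | C#CCO[Si](C)(C)C(C)(C)C | starting material
21 | methyl[3-(TBSO)prop-1-yn-1-yl]zinc | C[Zn]C#CCO[Si](C)(C)C(C)(C)C | intermediate
22 | (4R,5E,8R,9Z)-1,8,12-tris(TBSO)-6,10-dimethyldodeca-5,9-dien-2-yn-4-ol | O[C@@H](C#CCO[Si](C)(C)C(C)(C)C)/C=C(\C)C[C@@H](O[Si](C)(C)C(C)(C)C)/C=C(/C)CCO[Si](C)(C)C(C)(C)C | intermediate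
23 | sodium bis(2-methoxyethoxy) cyclic alkenylaluminate of 22 (2,5-dihydro-1,2-oxaluminole; Al bound to C11 and to the C6 oxygen) | [Na+].COCCO[Al-]1(OCCOC)O[C@@H](C=C1CO[Si](C)(C)C(C)(C)C)/C=C(\C)C[C@@H](O[Si](C)(C)C(C)(C)C)/C=C(/C)CCO[Si](C)(C)C(C)(C)C | intermediate
24 | (2Z,4R,5E,8R,9Z)-1,8,12-tris(TBSO)-2-iodo-6,10-dimethyldodeca-2,5,9-trien-4-ol | O[C@@H](/C=C(\I)CO[Si](C)(C)C(C)(C)C)/C=C(\C)C[C@@H](O[Si](C)(C)C(C)(C)C)/C=C(/C)CCO[Si](C)(C)C(C)(C)C | intermediate
25 | (5R)-5-[(1E,4R,5Z)-4,8-bis(TBSO)-2,6-dimethylocta-1,5-dien-1-yl]-3-[(TBSO)methyl]furan-2(5H)-one | O=C1O[C@@H](C=C1CO[Si](C)(C)C(C)(C)C)/C=C(\C)C[C@@H](O[Si](C)(C)C(C)(C)C)/C=C(/C)CCO[Si](C)(C)C(C)(C)C | intermediate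
26 | (5R)-5-[(1E,4R,5Z)-8-hydroxy-4-(TBSO)-2,6-dimethylocta-1,5-dien-1-yl]-3-(hydroxymethyl)furan-2(5H)-one | O=C1O[C@@H](C=C1CO)/C=C(\C)C[C@@H](O[Si](C)(C)C(C)(C)C)/C=C(/C)CCO | intermediate
27 | (5R)-3-(bromomethyl)-5-[(1E,4R,5Z)-8-hydroxy-4-(TBSO)-2,6-dimethylocta-1,5-dien-1-yl]furan-2(5H)-one | O=C1O[C@@H](C=C1CBr)/C=C(\C)C[C@@H](O[Si](C)(C)C(C)(C)C)/C=C(/C)CCO | intermediate
28 | (3Z,5R,7E)-8-[(2R)-4-(bromomethyl)-5-oxo-2,5-dihydrofuran-2-yl]-5-(TBSO)-3,7-dimethylocta-3,7-dienal | O=C1O[C@@H](C=C1CBr)/C=C(\C)C[C@@H](O[Si](C)(C)C(C)(C)C)/C=C(/C)CC=O | intermediate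
29 | dichloro({(5R)-5-[(1E,4R,5Z)-2,6-dimethyl-8-oxo-4-(TBSO)octa-1,5-dien-1-yl]-2-oxo-2,5-dihydrofuran-3-yl}methyl)chromium (trivalent chromium) | O=C1O[C@@H](C=C1C[Cr](Cl)Cl)/C=C(\C)C[C@@H](O[Si](C)(C)C(C)(C)C)/C=C(/C)CC=O | intermediate
30 | (3aR,4S,6Z,8R,10E,11aR)-4-hydroxy-8-(TBSO)-6,10-dimethyl-3-methylidene-3a,4,5,8,9,11a-hexahydrocyclodeca[b]furan-2(3H)-one | C=C1C(=O)O[C@@H]2/C=C(\C)C[C@@H](O[Si](C)(C)C(C)(C)C)/C=C(/C)C[C@H](O)[C@@H]12 | intermediate
31 | C8-alkoxytriphenylphosphonium ion of 30 paired with the carboxylate of 9 | C=C1C(=O)O[C@@H]2/C=C(\C)C[C@@H](O[Si](C)(C)C(C)(C)C)/C=C(/C)C[C@H](O[P+](c3ccccc3)(c3ccccc3)c3ccccc3)[C@@H]12.[O-]C(=O)[C@]1(CO[Si](C)(C)C(C)(C)C)O[C@@H]1C | intermediate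
32 | (3aR,4R,6Z,8R,10E,11aR)-8-(TBSO)-6,10-dimethyl-3-methylidene-2-oxo-2,3,3a,4,5,8,9,11a-octahydrocyclodeca[b]furan-4-yl (2R,3R)-2-[(TBSO)methyl]-3-methyloxirane-2-carboxylate | C=C1C(=O)O[C@@H]2/C=C(\C)C[C@@H](O[Si](C)(C)C(C)(C)C)/C=C(/C)C[C@@H](OC(=O)[C@]3(CO[Si](C)(C)C(C)(C)C)O[C@@H]3C)[C@@H]12 | intermediate
33 | (3aR,4R,6Z,8R,10E,11aR)-8-hydroxy-6,10-dimethyl-3-methylidene-2-oxo-2,3,3a,4,5,8,9,11a-octahydrocyclodeca[b]furan-4-yl (2R,3R)-2-(hydroxymethyl)-3-methyloxirane-2-carboxylate | C=C1C(=O)O[C@@H]2/C=C(\C)C[C@@H](O)/C=C(/C)C[C@@H](OC(=O)[C@]3(CO)O[C@@H]3C)[C@@H]12 | target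

Total step count: 22 (epoxy acid 9 in steps 1–6, main chain in steps 7–22).
Longest linear sequence: 16 steps (10 to 33, steps 7–22).

Steps most likely to fail

Step 20. The allylchromium may add intermolecularly (dimers and oligomers), be protonated before it cyclises, or close through the face syn to the C5 branch or through the chair with C9 axial, which would give another C7/C8 diastereomer; the β,γ-unsaturated aldehyde may also slip into conjugation first. The fallback sets out from 27 and comes back to the route at 32. Stannylation of 27 with hexabutylditin and Pd(PPh3)4 in THF would give the allylstannane (5R)-5-[(1E,4R,5Z)-8-hydroxy-4-(TBSO)-2,6-dimethylocta-1,5-dien-1-yl]-3-[(tributylstannyl)methyl]furan-2(5H)-one F1. Buffered Dess–Martin oxidation would give the stannyl aldehyde (3Z,5R,7E)-5-(TBSO)-3,7-dimethyl-8-{(2R)-5-oxo-4-[(tributylstannyl)methyl]-2,5-dihydrofuran-2-yl}octa-3,7-dienal F2. BF3·OEt2 in CH2Cl2 at −78 °C and high dilution would close the same C7–C8 bond through an open, Lewis-acid-activated transition state, which favours the 7,8-syn alcohol (3aR,4R,6Z,8R,10E,11aR)-4-hydroxy-8-(TBSO)-6,10-dimethyl-3-methylidene-3a,4,5,8,9,11a-hexahydrocyclodeca[b]furan-2(3H)-one F3. Yamaguchi esterification of F3 with 9 (2,4,6-trichlorobenzoyl chloride, Et3N, DMAP, toluene), with retention at C8, would then give 32.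

Step 21. The activated C8 alcohol may eliminate toward C8=C9 or C7=C8, the carboxylate may attack phosphorus so that the ester forms with retention, and the phosphine may add to the α-methylene lactone. The fallback sets out from 30 and comes back at 32. Chloromethanesulfonyl chloride and pyridine in CH2Cl2 at 0 °C would give the sulfonate (3aS,4S,6Z,8R,10E,11aR)-8-(TBSO)-6,10-dimethyl-3-methylidene-2-oxo-2,3,3a,4,5,8,9,11a-octahydrocyclodeca[b]furan-4-yl chloromethanesulfonate F4. SN2 displacement with the caesium salt of 9 (Cs2CO3, 18-crown-6, toluene, 50 °C) would then give 32 with inversion.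

Step 15. The alkenylaluminate may lose the C13 silanolate to give an allene, hydroalumination may partly place aluminium on C7, and the doubly allylic C6 alcohol may ionise during iodination. The fallback sets out from 19 and comes back at 25, building the butenolide by ring-closing metathesis instead. Addition of trimethylsilylacetylene to 19 under the conditions of step 14 would give (3R,4E,7R,8Z)-7,11-bis(TBSO)-5,9-dimethyl-1-(trimethylsilyl)undeca-4,8-dien-1-yn-3-ol F5. K2CO3 in MeOH would give the terminal alkyne (3R,4E,7R,8Z)-7,11-bis(TBSO)-5,9-dimethylundeca-4,8-dien-1-yn-3-ol F6. Semi-hydrogenation (H2, Pd/CaCO3 poisoned with Pb(OAc)2, quinoline) would give the divinyl carbinol (3S,4E,7R,8Z)-7,11-bis(TBSO)-5,9-dimethylundeca-1,4,8-trien-3-ol F7. Esterification with 2-[(TBSO)methyl]prop-2-enoic acid (DCC, DMAP, CH2Cl2) would give the acrylate (3S,4E,7R,8Z)-7,11-bis(TBSO)-5,9-dimethylundeca-1,4,8-trien-3-yl 2-[(TBSO)methyl]prop-2-enoate F8. Ring-closing metathesis with the second-generation Grubbs catalyst (CH2Cl2, 40 °C) would then give 25.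

Further compounds

F1 | step 20 | (5R)-5-[(1E,4R,5Z)-8-hydroxy-4-(TBSO)-2,6-dimethylocta-1,5-dien-1-yl]-3-[(tributylstannyl)methyl]furan-2(5H)-one | O=C1O[C@@H](C=C1C[Sn](CCCC)(CCCC)CCCC)/C=C(\C)C[C@@H](O[Si](C)(C)C(C)(C)C)/C=C(/C)CCO
F2 | step 20 | (3Z,5R,7E)-5-(TBSO)-3,7-dimethyl-8-{(2R)-5-oxo-4-[(tributylstannyl)methyl]-2,5-dihydrofuran-2-yl}octa-3,7-dienal | O=C1O[C@@H](C=C1C[Sn](CCCC)(CCCC)CCCC)/C=C(\C)C[C@@H](O[Si](C)(C)C(C)(C)C)/C=C(/C)CC=O
F3 | step 20 | (3aR,4R,6Z,8R,10E,11aR)-4-hydroxy-8-(TBSO)-6,10-dimethyl-3-methylidene-3a,4,5,8,9,11a-hexahydrocyclodeca[b]furan-2(3H)-one | C=C1C(=O)O[C@@H]2/C=C(\C)C[C@@H](O[Si](C)(C)C(C)(C)C)/C=C(/C)C[C@@H](O)[C@@H]12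
F4 | step 21 | (3aS,4S,6Z,8R,10E,11aR)-8-(TBSO)-6,10-dimethyl-3-methylidene-2-oxo-2,3,3a,4,5,8,9,11a-octahydrocyclodeca[b]furan-4-yl chloromethanesulfonate | C=C1C(=O)O[C@@H]2/C=C(\C)C[C@@H](O[Si](C)(C)C(C)(C)C)/C=C(/C)C[C@H](OS(=O)(=O)CCl)[C@@H]12
F5 | step 15 | (3R,4E,7R,8Z)-7,11-bis(TBSO)-5,9-dimethyl-1-(trimethylsilyl)undeca-4,8-dien-1-yn-3-ol | O[C@@H](C#C[Si](C)(C)C)/C=C(\C)C[C@@H](O[Si](C)(C)C(C)(C)C)/C=C(/C)CCO[Si](C)(C)C(C)(C)C
F6 | step 15 | (3R,4E,7R,8Z)-7,11-bis(TBSO)-5,9-dimethylundeca-4,8-dien-1-yn-3-ol | O[C@@H](C#C)/C=C(\C)C[C@@H](O[Si](C)(C)C(C)(C)C)/C=C(/C)CCO[Si](C)(C)C(C)(C)C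
F7 | step 15 | (3S,4E,7R,8Z)-7,11-bis(TBSO)-5,9-dimethylundeca-1,4,8-trien-3-ol | O[C@@H](C=C)/C=C(\C)C[C@@H](O[Si](C)(C)C(C)(C)C)/C=C(/C)CCO[Si](C)(C)C(C)(C)C
F8 | step 15 | (3S,4E,7R,8Z)-7,11-bis(TBSO)-5,9-dimethylundeca-1,4,8-trien-3-yl 2-[(TBSO)methyl]prop-2-enoate | C=C(CO[Si](C)(C)C(C)(C)C)C(=O)O[C@@H](C=C)/C=C(\C)C[C@@H](O[Si](C)(C)C(C)(C)C)/C=C(/C)CCO[Si](C)(C)C(C)(C)C
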